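## The problem

The target 33 is a heliangolide-type germacranolide: a ten-membered carbocycle (C1–C10) fused trans across C6–C7 to an α-methylene γ-lactone (C11–C13), with a Z trisubstituted C4=C5 alkene, an allylic hydroxyl at C3, a trans epoxide spanning C1 and the quaternary C10, and at C8 the ester of (2R,3R)-2,3-dimethyloxirane-2-carboxylic (epoxyangelic) acid. Closing a ten-membered ring from a chain pays a heavy entropic and transannular price, so the ring is better uncovered from a bicycle than closed. Of the six ring stereocentres (1R,3S,6R,7R,8R,10R), C6, C7 and C8 are contiguous and can be relayed from C7, C10 can be read from C8 (1,3) and C1 from C10 (1,2), whereas C3 is remote from all of them and needs a reagent-controlled step. The exocyclic methylene is a Michael and radical acceptor, the 1,10-epoxide next to the C4=C5 alkene cyclises across the ring under acid, and both esters are base-labile. Medium-ring 1,6-diketones met on the way are prone to transannular aldol reaction. The enabling feature is that C1 and C6, opposite each other on the ring, both bear oxygen, and that the ten ring carbons with C14 (on C10) and C15 (on C4) map onto 1,6-dimethylnaphthalene. If C1 and C6 are joined they become the fusion carbons of a bicyclo[4.4.0] skeleton, and cleaving a C1=C6 fusion alkene writes both oxygens and the ten-membered ring in one operation. The two cis alkenes left by such a cleavage (C3=C4, C8=C9) each lie β,γ to a carbonyl, which allows oxygen to be relayed to C3 and to C8.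

## Retrosynthesis

Methylene and silyl ether (33 ⇒ 32 ⇒ 28). The O–Si bond at C3 and the C11=C13 bond are cut last. Cutting the C8 ester last instead would leave a hindered hydroxyl to acylate beside a free allylic alcohol. With the methylene absent, 28 has one acidic C–H (C11), and the Michael acceptor is kept away from the hydride, radical and amine steps. The forward steps must aminomethylate a lactone enolate (29, then 30 and 31) beside a hindered, non-enolisable ester and then desilylate under buffered conditions.

Epoxide (28 ⇒ 26 ⇒ 25 ⇒ 23). The C1–O bond of the epoxide is cut to the 1α,10α-diol 26, closure running through mesylate 27 with inversion at C1. The C1–H bond is cut to hydroxy ketone 25, and the C10–O bond with the C9–H bond to enone 23 (through hydroperoxide 24). The neighbouring option, epoxidation of a 1(10)E alkene, needs a trans-cyclodecene that the C1 ketone does not deliver with defined geometry. The carbonyl route uses the C1 ketone left by the ring cleavage and lets each centre be set by its neighbour: C8 shields C10, and C10 directs C1 by chelation. The forward steps must hydrate the enone at C10 on the α face and keep the diol intact until closure.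

C8 ester (23 ⇒ 18 + 22; 22 ⇒ 21 ⇒ 20 ⇒ 19). The C8–O bond is cut with inversion, to the 8α-alcohol 18 and acid 22. The alcohol expected from the next disconnection is the 8α epimer, so esterification and inversion are merged in one Mitsunobu step. Acid 22 is made from angelic acid 19 through allylic alcohol 20 and epoxy alcohol 21, so its two stereocentres are fixed before coupling. Epoxidising an angelate on the macrocycle would have to choose among four alkenes.

C8 oxygen (18 ⇒ 17 ⇒ 16). The C8–O bond is cut and the C9=C10 alkene returned to C8=C9; the retron is the β,γ-epoxy ketone 17 derived from 16. Only the C1 carbonyl can relay oxygen to C8, and the same opening erases the racemic C10 centre and prepares C10 as an enone carbon. Direct hydration of C8=C9 has no regiochemical bias. The forward step needs chemoselective and face-selective epoxidation.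

Lactone (16 ⇒ 15 ⇒ 14 ⇒ 13 ⇒ 11 ⇒ 8 + 9). The ketal is removed (16 ⇒ 15). The lactone C6–O bond is cut with inversion (15 ⇒ hydroxy acid 14 ⇒ cis-lactone 13), then the C6–H bond (13 ⇒ alkoxide 12 ⇒ ketone 11), then the C7–C11 bond (11 ⇒ enolate 10 ⇒ 8 + methyl bromoacetate 9). In 8 the C6 carbonyl is an enone whose only kinetic enolate is at C7, and C1 is masked. The cis/trans problem of the fusion is turned into an anti hydride addition followed by a Mitsunobu inversion.

C3 oxygen and carbonyl differentiation (8 ⇒ 7 ⇒ 6 ⇒ 5 ⇒ 4). After removal of the ketal and silyl groups, the C3–O bond and the C4=C5 alkene are traced through epoxide 5 to the C3=C4 alkene of diketone 4. This is the only point where absolute configuration enters, and the trisubstituted alkene is the one good substrate for a chiral dioxirane. The opening also turns C6 into an enone, which distinguishes the two carbonyls for everything above.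

Ring (4 ⇒ 3 ⇒ 2 ⇒ 1). The two carbonyl carbons C1 and C6 are reconnected, through ozonide 3, as the tetrasubstituted fusion alkene of tetrahydronaphthalene 2, which is the Birch product of 1,6-dimethylnaphthalene 1. Twelve of the twenty carbons and the whole ring are bought in two steps; the forward cleavage must pick one alkene out of three.

## Roads not taken

Alternative 1: The ring would be cut at C5–C6. The open-chain iodoalkyne aldehyde A2 would be closed by an intramolecular Nozaki–Hiyama–Kishi alkynylation (CrCl2, catalytic NiCl2) to the cyclodec-4-yn-6-ol A1. Its merits are that C1, C3, C7, C8 and C10 are set on an open chain by reagent-controlled reactions, that only C6 arises in the ring-forming step, and that the alkyne is a handle for a syn addition giving the cis ring alkene. Its weak points are a bent ten-membered cycloalkyne that must form at high dilution with stoichiometric CrCl2, an uncertain configuration at C6, a regiocontrolled methyl addition to the alkyne to place C15 on C4 beside an epoxide, and a long linear sequence to A2. In stereocontrol this road is better than the chosen one. The chosen plan sets against it a ring that costs two steps from a commodity arene and needs no macrocyclisation, at the price of remote stereocontrol on the ring.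

Alternative 2: The cut is C9–C10. The bromomethyl ketone A4, with the lactone already in place, would be treated with SmI2, which joins C9 to the C10 carbonyl carbon in a Reformatsky-type closure and gives the 10-hydroxy-8-ketone A3. The tertiary C10 carbinol and the ring would form together, and C1, C3, C6 and C7 come from open-chain chemistry. Against it, the C10 face is decided inside a ten-membered transition state, simple reduction of the C–Br bond competes, A3 is a β-hydroxy ketone open to retro-aldol cleavage, C8 still needs a β-selective reduction, and the epoxide still needs an inversion at C1. For the C1/C10 pair it is at least as good as the chosen plan, since C1 is fixed beforehand. The chosen plan sets against it that no medium ring has to be closed and that C10 is made on a preformed ring whose C8 ester can steer it.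

Alternative 3: The cut is C8–C9, with C1–C6 as the bond that breaks. The potassium alkoxide A6, a trans-dialkenyl cyclohexenol reached from the terpene chiral pool, would undergo an anionic oxy-Cope rearrangement through a chair to the (4Z,1(10)E)-dien-6-one A5. The ring expands without dilution, and the chair fixes the 1(10)E alkene and C8 together, so a biomimetic epoxidation and the C8 oxygen come directly; in this it is stronger than the chosen plan. Its weak points are that A6 needs enone transposition, C3 oxygenation and a vinyl addition anti to the isopropenyl group, that the ring alkene can compete as a Cope partner, that the E,Z-cyclodecadienone A5 is prone to Cope and transannular reactions, and that C7 alkylation and C6 reduction remain to be solved as in the chosen plan. The chosen plan sets against it a flat achiral precursor and a shorter way to the ring, and pays with more steps for C8 and the epoxide.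

Key step: step 2

Conventions: ring atoms carry the germacrane numbers of the target (C1–C10 ring, C11–C13 lactone, C14 on C10, C15 on C4); α and β refer to the usual drawing in which the C3 hydroxyl and the C8 acyloxy group are β.

Assumption: C10 is enolisable next to the C1 carbonyl and is carried as a mixture of epimers from 5 to 17 (written without configuration there); it becomes sp2 in 18 and is set in step 15.

Step 1
Reactants: 1 1,6-dimethylnaphthalene
Product: 2 1,6-dimethyl-1,4,5,8-tetrahydronaphthalene (racemic)
Conditions: Na, NH3 (l), EtOH, THF, −78 to −33 °C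
Reagents that add atoms: none
Why: Birch reduction of a naphthalene to the isotetralin: each ring is reduced 1,4, the tetrasubstituted fusion alkene (future C1=C6) is kept and C15 stays on an alkene carbon; protonation at C10 creates the only, racemic, stereocentre.

Step 2
Reactants: 2 1,6-dimethyl-1,4,5,8-tetrahydronaphthalene
Product: 4 (3Z,8Z)-4,10-dimethylcyclodeca-3,8-diene-1,6-dione (racemic at C10), via secondary ozonide 3 (not isolated)
Conditions: O3 (1.0 equiv), CH2Cl2, −78 °C, Sudan Red 7B end point; Me2S, −78 °C to rt; neutral work-up
Reagents that add atoms: ozone, [O-][O+]=O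
Why: Ozone adds as a 1,3-dipole to the C1=C6 fusion alkene; the primary ozonide fragments by the Criegee mechanism to a ketone and a carbonyl oxide held together by the two four-carbon bridges, these recombine to ozonide 3, and dimethyl sulfide reduces it to the two ketones. The closest known reaction is the ozonolysis of Δ9,10-octalin to cyclodecane-1,6-dione and the cleavage of the central alkene of isotetralin. No ring is closed by bond formation: the ten-membered ring appears when the bond shared by the two six-membered rings is cut. No stereocentre is formed and C10 is untouched. The step needs chemoselectivity among three alkenes; the tetrasubstituted alkene is the most electron-rich, and one equivalent at −78 °C with a dye end point limits attack on C3=C4. Both remaining alkenes stay cis because each was part of a six-membered ring. Neutral work-up avoids transannular aldol reaction of the 1,6-dione.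

Step 3
Reactants: 4 (3Z,8Z)-4,10-dimethylcyclodeca-3,8-diene-1,6-dione
Product: 6 (3S,4Z,8Z)-3-hydroxy-4,10-dimethylcyclodeca-4,8-diene-1,6-dione, via epoxy diketone 5 (not isolated)
Conditions: 1,2:4,5-di-O-isopropylidene-β-L-erythro-2,3-hexodiulo-2,6-pyranose (L-fructose-derived Shi ketone, 30 mol%), KHSO5 (as 2KHSO5·KHSO4·K2SO4), K2CO3, Bu4NHSO4, MeCN/CH2(OMe)2/aq. Na2B4O7 buffer, 0 °C; extract; then Et3N, CH2Cl2, 0 °C
Reagents that add atoms: potassium peroxymonosulfate, [K+].[O-]S(=O)(=O)OO
Why: Shi epoxidation: the chiral dioxirane takes the trisubstituted C3=C4 alkene (the cis-disubstituted C8=C9 is a poor substrate) through the spiro transition state, and the L-series ketone should give the (3S,4R)-epoxide 5. Et3N then opens the β,γ-epoxy ketone by E1cB through the C6 enolate with loss of the weaker tertiary C4–O bond; C3 keeps its configuration and the new enone should be Z, the ring-cis geometry being the less strained one in a ten-membered ring.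

Step 4
Reactants: 6 (3S,4Z,8Z)-3-hydroxy-4,10-dimethylcyclodeca-4,8-diene-1,6-dione
Product: 7 3-O-tert-butyldimethylsilyl ether of 6
Conditions: TBSCl, imidazole, DMF, 0 °C to rt
Reagents that add atoms: tert-butyldimethylsilyl chloride, C[Si](C)(Cl)C(C)(C)C
Why: Silylation of the secondary allylic alcohol; prompt protection stops retro-aldol or dehydration of the β-hydroxy ketone (C1) and hemiketal formation onto C6.

Step 5
Reactants: 7 3-O-tert-butyldimethylsilyl ether of 6
Product: 8 C1 ethylene ketal of 7 (C6 enone free)
Conditions: (Me3SiOCH2)2, Me3SiOSO2CF3 (5 mol%), CH2Cl2, −78 to −40 °C; pyridine quench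
Reagents that add atoms: 1,2-bis(trimethylsilyloxy)ethane, C[Si](C)(C)OCCO[Si](C)(C)C
Why: Noyori ketalisation distinguishes the saturated C1 ketone from the conjugated, β,β-disubstituted C6 enone, and at low temperature leaves the silyl ether and the skipped alkene in place.

Step 6
Reactants: 8 C1 ethylene ketal of 7; 9 methyl bromoacetate
Product: 11 (7R)-7-(methoxycarbonylmethyl) ketone (C11 on the β face), via lithium enolate 10 (not isolated)
Conditions: LiN(i-Pr)2, THF, −78 °C; 9, DMPU, −78 to −40 °C
Reagents that add atoms: none
Why: Kinetic α′-deprotonation of the enone at C7 and SN2 alkylation of the enolate at its α carbon; the face is chosen by macrocyclic stereocontrol (peripheral attack on the ring-cis enolate) and should place C11 β.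

Step 7
Reactants: 11 (7R)-7-(methoxycarbonylmethyl) ketone
Product: 13 cis-fused 6β,12-lactone (6-epi lactone), via lithium alkoxide 12 (not isolated)
Conditions: LiBH(s-Bu)3, THF, −78 °C; warm to 0 °C; aq. NH4Cl
Reagents that add atoms: none
Why: The β,β-disubstituted enone is reduced 1,2; the bulky hydride adds opposite the C7 side chain (Felkin–Anh, as with 2-substituted cycloalkanones), and the 6β-alkoxide closes onto the methyl ester.

Step 8
Reactants: 13 cis-fused 6β,12-lactone
Product: 15 trans-fused 6α,12-lactone (C1 ketal), via hydroxy acid 14 (not isolated)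
Conditions: LiOH, THF/H2O, 0 °C; HCl to pH 5, cold extraction; PPh3, DIAD, THF (0.01 M), 0 °C
Reagents that add atoms: lithium hydroxide, [Li+].[OH-]
Why: Saponification followed by Mitsunobu lactonisation: the carboxylate displaces the activated allylic C6 oxygen by SN2, inverts C6 and gives the trans ring fusion of the target; the hydroxy acid is kept cold and used at once so that it does not close back to 13.

Step 9
Reactants: 15 trans-fused 6α,12-lactone (C1 ketal)
Product: 16 trans-fused lactone C1 ketone
Conditions: pyridinium p-toluenesulfonate (20 mol%), acetone/H2O, 50 °C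
Reagents that add atoms: water, O
Why: Acetal hydrolysis under mild acid that the secondary silyl ether and the lactone tolerate; the deconjugated position of C8=C9 is expected to be the stable one in the ten-membered ring.

Step 10
Reactants: 16 trans-fused lactone C1 ketone
Product: 18 8α-hydroxy-9Z-en-1-one lactone, via 8α,9α-epoxide 17 (not isolated)
Conditions: mCPBA (1.05 equiv), NaHCO3, CH2Cl2, 0 °C; then DBU, 0 °C
Reagents that add atoms: 3-chloroperoxybenzoic acid, OOC(=O)c1cccc(Cl)c1
Why: Prilezhaev epoxidation of C8=C9; C4=C5 is deactivated by two allylic C–O bonds and screened by the silyl ether, and the peracid should come from the face opposite the C7 side chain (α). DBU opens the β,γ-epoxy ketone by E1cB through the C1 enolate at C10, the only enolisable position that can open it, which gives the 8α-alcohol and removes the C10 stereocentre; low temperature limits lactone migration from O6 to O8 and loss of the C3 silyloxy group.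

Step 11
Reactants: 19 angelic acid
Product: 20 (Z)-2-methylbut-2-en-1-ol
Conditions: LiAlH4, Et2O, 0 °C
Reagents that add atoms: none
Why: Hydride reduction of the conjugated acid to the allylic alcohol; at 0 °C the Z geometry is kept.

Step 12
Reactants: 20 (Z)-2-methylbut-2-en-1-ol
Product: 21 (2S,3R)-(2,3-dimethyloxiran-2-yl)methanol
Conditions: Ti(OiPr)4 (10 mol%), L-(+)-diisopropyl tartrate (12 mol%), t-BuOOH, 4 Å molecular sieves, CH2Cl2, −20 °C
Reagents that add atoms: tert-butyl hydroperoxide, CC(C)(C)OO
Why: Sharpless asymmetric epoxidation; the L-(+)-tartrate complex delivers oxygen to the face that gives (2S,3S) products from E-allylic alcohols, which for this Z-allylic alcohol is the (2S,3R)-epoxy alcohol.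

Step 13
Reactants: 21 (2S,3R)-(2,3-dimethyloxiran-2-yl)methanol
Product: 22 (2R,3R)-2,3-dimethyloxirane-2-carboxylic acid
Conditions: 2,2,6,6-tetramethylpiperidin-1-oxyl (TEMPO, 20 mol%), PhI(OAc)2, MeCN/H2O (1:1), rt
Reagents that add atoms: water, O
Why: Oxoammonium oxidation of the primary alcohol through the aldehyde hydrate to the acid; the epoxide is not touched, and the descriptor at C2 changes only because the priorities change.

Step 14
Reactants: 18 8α-hydroxy-9Z-en-1-one lactone; 22 (2R,3R)-2,3-dimethyloxirane-2-carboxylic acid
Product: 23 8β-[(2R,3R)-2,3-dimethyloxirane-2-carbonyloxy]-9Z-en-1-one lactone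
Conditions: PPh3, DIAD, toluene, 0 °C to rt
Reagents that add atoms: none
Why: Mitsunobu esterification: the glycidic acid is acidic enough to protonate the betaine, and its carboxylate displaces the C8 oxyphosphonium by SN2, so the 8α-alcohol becomes the 8β-ester; attack at C10 (SN2′) is blocked because C10 is fully substituted.

Step 15
Reactants: 23 8β-[(2R,3R)-2,3-dimethyloxirane-2-carbonyloxy]-9Z-en-1-one lactone
Product: 25 10α-hydroxy-1-ketone, via 10α-hydroperoxide 24 (not isolated)
Conditions: Mn(dpm)3 [tris(dipivaloylmethanato)manganese] (5 mol%), PhSiH3, O2 (1 atm), i-PrOH/CH2Cl2, 0 °C; then P(OEt)3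
Reagents that add atoms: dioxygen, O=O
Why: Mukaiyama-type reductive α-hydroxylation of an enone: a manganese hydride transfers a hydrogen atom to C9, the tertiary C10 radical next to the carbonyl is trapped by O2 on the face opposite the bulky 8β-ester (α), and the phosphite reduces the hydroperoxide. The conjugated alkene is a faster hydrogen-atom acceptor than the hindered C4=C5 alkene.

Step 16
Reactants: 25 10α-hydroxy-1-ketone
Product: 26 1α,10α-diol
Conditions: Zn(BH4)2, Et2O, −30 °C; aq. NH4Cl
Reagents that add atoms: none
Why: Chelation-controlled reduction of an α-hydroxy ketone (Cram chelate): zinc bridges the C1 carbonyl and the C10 hydroxyl and hydride enters from the side of the small C14 methyl, which gives the diol whose closure leads to the trans epoxide; esters and lactone are inert.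

Step 17
Reactants: 26 1α,10α-diol
Product: 28 1β,10α-epoxide (11,13-dihydro 3-O-silyl ether of the target), via 1α-mesylate 27 (not isolated)
Conditions: MsCl, Et3N, CH2Cl2, −10 °C; then DBU, 0 °C to rt
Reagents that add atoms: none
Why: Only the secondary C1 hydroxyl is sulfonylated; intramolecular Williamson displacement by the tertiary C10 oxygen inverts C1 and gives the trans epoxide.

Step 18
Reactants: 28 1β,10α-epoxide
Product: 32 3-O-tert-butyldimethylsilyl ether of the target, via lactone enolate 29 (not isolated), via Mannich base 30 (not isolated), via ammonium iodide 31 (not isolated)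
Conditions: LiN(i-Pr)2, THF, −78 °C; Me2N=CH2 I (dimethylmethyleneammonium iodide), −78 to 0 °C; MeI, MeOH; NaHCO3, CH2Cl2/H2O
Reagents that add atoms: dimethylmethyleneammonium iodide, C=[N+](C)C.[I-]
Why: Mannich reaction of the lactone enolate, quaternisation and E1cB loss of trimethylamine; C11–H is the only acidic C–H because the C8 ester has a quaternary α-carbon, and at −78 °C the enolate is trapped before it can attack that hindered ester.

Step 19
Reactants: 32 3-O-tert-butyldimethylsilyl ether of the target
Product: 33 CNP0268255.1
Conditions: Bu4NF, AcOH (1:1), THF, 0 °C to rt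
Reagents that add atoms: none
Why: Fluoride desilylation buffered with acetic acid, which spares the methylene lactone from base and the 1,10-epoxide beside C4=C5 from acid.

Compound list
1 | 1,6-dimethylnaphthalene | Cc1cccc2cc(C)ccc12 | starting material
2 | 1,6-dimethyl-1,4,5,8-tetrahydronaphthalene (racemic) | CC1=CCC2=C(C1)CC=CC2C | intermediate
3 | secondary ozonide of the C1=C6 alkene of 2 (1,2,4-trioxolane spanning C1 and C6) | C/C1=C/CC2(O3)OOC3(C1)C/C=C\C2C | intermediate
4 | (3Z,8Z)-4,10-dimethylcyclodeca-3,8-diene-1,6-dione (racemic at C10) | O=C1C/C=C(C)\CC(=O)C/C=C\C1C | intermediate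
5 | (3S,4R)-3,4-epoxy-4,10-dimethylcyclodec-8Z-ene-1,6-dione (C10 epimers) | O=C1C[C@@H]2O[C@]2(C)CC(=O)C/C=C\C1C | intermediate
6 | (3S,4Z,8Z)-3-hydroxy-4,10-dimethylcyclodeca-4,8-diene-1,6-dione (C10 epimers) | O=C1C[C@H](O)/C(C)=C\C(=O)C/C=C\C1C | intermediate
7 | 3-O-tert-butyldimethylsilyl ether of 6 | O=C1C[C@H](O[Si](C)(C)C(C)(C)C)/C(C)=C\C(=O)C/C=C\C1C | intermediate
8 | C1 ethylene ketal of 7 | C12(OCCO1)C[C@H](O[Si](C)(C)C(C)(C)C)/C(C)=C\C(=O)C/C=C\C2C | intermediate
9 | methyl bromoacetate | COC(=O)CBr | starting material
10 | lithium enolate of 8 (C6–OLi, C6=C7, ring-cis) | C12(OCCO1)C[C@H](O[Si](C)(C)C(C)(C)C)/C(C)=C\C(O[Li])=C/C=C\C2C | intermediate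
11 | (7R)-7-(methoxycarbonylmethyl) ketone (C11 β) | C12(OCCO1)C[C@H](O[Si](C)(C)C(C)(C)C)/C(C)=C\C(=O)[C@H](CC(=O)OC)/C=C\C2C | intermediate
12 | lithium 6β-alkoxide of the hydroxy ester from 11 | C12(OCCO1)C[C@H](O[Si](C)(C)C(C)(C)C)/C(C)=C\[C@H](O[Li])[C@H](CC(=O)OC)/C=C\C2C | intermediate
13 | cis-fused 6β,12-lactone (O6 β, C11 β) | C12(OCCO1)C[C@H](O[Si](C)(C)C(C)(C)C)/C(C)=C\[C@@H]3OC(=O)C[C@@H]3/C=C\C2C | intermediate
14 | 6β-hydroxy acid from 13 | C12(OCCO1)C[C@H](O[Si](C)(C)C(C)(C)C)/C(C)=C\[C@H](O)[C@H](CC(=O)O)/C=C\C2C | intermediate
15 | trans-fused 6α,12-lactone, C1 ketal | C12(OCCO1)C[C@H](O[Si](C)(C)C(C)(C)C)/C(C)=C\[C@H]3OC(=O)C[C@@H]3/C=C\C2C | intermediate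
16 | trans-fused 6α,12-lactone, C1 ketone (C10 epimers) | O=C1C[C@H](O[Si](C)(C)C(C)(C)C)/C(C)=C\[C@H]2OC(=O)C[C@@H]2/C=C\C1C | intermediate
17 | 8α,9α-epoxide of 16 | O=C1C[C@H](O[Si](C)(C)C(C)(C)C)/C(C)=C\[C@H]2OC(=O)C[C@@H]2[C@H]3O[C@H]3C1C | intermediate
18 | 8α-hydroxy-9Z-en-1-one lactone | O=C1C[C@H](O[Si](C)(C)C(C)(C)C)/C(C)=C\[C@H]2OC(=O)C[C@@H]2[C@@H](O)/C=C1/C | intermediate
19 | angelic acid, (Z)-2-methylbut-2-enoic acid | C/C=C(/C)C(=O)O | starting material
20 | (Z)-2-methylbut-2-en-1-ol | C/C=C(/C)CO | intermediate
21 | (2S,3R)-(2,3-dimethyloxiran-2-yl)methanol | OC[C@]1(C)O[C@@H]1C | intermediate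
22 | (2R,3R)-2,3-dimethyloxirane-2-carboxylic acid | OC(=O)[C@]1(C)O[C@@H]1C | intermediate
23 | 8β-[(2R,3R)-2,3-dimethyloxirane-2-carbonyloxy]-9Z-en-1-one lactone | O=C1C[C@H](O[Si](C)(C)C(C)(C)C)/C(C)=C\[C@H]2OC(=O)C[C@@H]2[C@H](OC(=O)[C@]3(C)O[C@@H]3C)/C=C1/C | intermediate
24 | 10α-hydroperoxy-1-ketone | O=C1C[C@H](O[Si](C)(C)C(C)(C)C)/C(C)=C\[C@H]2OC(=O)C[C@@H]2[C@H](OC(=O)[C@]3(C)O[C@@H]3C)C[C@@]1(C)OO | intermediate
25 | 10α-hydroxy-1-ketone | O=C1C[C@H](O[Si](C)(C)C(C)(C)C)/C(C)=C\[C@H]2OC(=O)C[C@@H]2[C@H](OC(=O)[C@]3(C)O[C@@H]3C)C[C@@]1(C)O | intermediate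
26 | 1α,10α-diol | O[C@H]1C[C@H](O[Si](C)(C)C(C)(C)C)/C(C)=C\[C@H]2OC(=O)C[C@@H]2[C@H](OC(=O)[C@]3(C)O[C@@H]3C)C[C@@]1(C)O | intermediate
27 | 1α-methanesulfonate of 26 | CS(=O)(=O)O[C@H]1C[C@H](O[Si](C)(C)C(C)(C)C)/C(C)=C\[C@H]2OC(=O)C[C@@H]2[C@H](OC(=O)[C@]3(C)O[C@@H]3C)C[C@@]1(C)O | intermediate
28 | 1β,10α-epoxide (11,13-dihydro 3-O-silyl ether of the target) | C1C(=O)O[C@@H]2/C=C(/C)[C@@H](O[Si](C)(C)C(C)(C)C)C[C@H]3O[C@]3(C)C[C@@H](OC(=O)[C@]3(C)O[C@@H]3C)[C@@H]12 | intermediate
29 | lithium enolate of lactone 28 | C1=C(O[Li])O[C@@H]2/C=C(/C)[C@@H](O[Si](C)(C)C(C)(C)C)C[C@H]3O[C@]3(C)C[C@@H](OC(=O)[C@]3(C)O[C@@H]3C)[C@@H]12 | intermediate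
30 | 11-(dimethylaminomethyl) lactone (C11 epimers) | CN(C)CC1C(=O)O[C@@H]2/C=C(/C)[C@@H](O[Si](C)(C)C(C)(C)C)C[C@H]3O[C@]3(C)C[C@@H](OC(=O)[C@]3(C)O[C@@H]3C)[C@@H]12 | intermediate
31 | 11-(trimethylammoniomethyl) lactone iodide | C[N+](C)(C)CC1C(=O)O[C@@H]2/C=C(/C)[C@@H](O[Si](C)(C)C(C)(C)C)C[C@H]3O[C@]3(C)C[C@@H](OC(=O)[C@]3(C)O[C@@H]3C)[C@@H]12.[I-] | intermediate
32 | 3-O-tert-butyldimethylsilyl ether of the target | C=C1C(=O)O[C@@H]2/C=C(/C)[C@@H](O[Si](C)(C)C(C)(C)C)C[C@H]3O[C@]3(C)C[C@@H](OC(=O)[C@]3(C)O[C@@H]3C)[C@@H]12 | intermediate
33 | CNP0268255.1, (1R,3S,4Z,6R,7R,8R,10R)-1,10-epoxy-3-hydroxy-8-[(2R,3R)-2,3-dimethyloxirane-2-carbonyloxy]germacra-4,11(13)-dien-12,6-olide | C=C1C(=O)O[C@@H]2/C=C(/C)[C@@H](O)C[C@H]3O[C@]3(C)C[C@@H](OC(=O)[C@]3(C)O[C@@H]3C)[C@@H]12 | target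

Total step count: 19. Longest linear sequence: 16 steps (steps 1–10 and 14–19); the acid 22 is made in a three-step branch (steps 11–13).

Least certain steps: 2 (the key step), 3, 6, 10, 14 and 15.

On step 2 (the key step): the most likely failure is incomplete chemoselectivity. Ozone distinguishes a tetrasubstituted from a trisubstituted alkene less sharply than peracids do, so cleavage of C3=C4 and over-oxidation can compete, and the 1,6-dione can undergo transannular aldol reaction during work-up. The fallback sets out from 2: epoxidation with mCPBA at −40 °C, which follows alkene substitution more steeply, should give the fusion epoxide F1 (the 4a,8a-epoxide of 2). H5IO6 in aqueous THF, which opens the epoxide and cleaves the glycol in one flask, then returns to the route at 4.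

On step 3: the epoxide may open toward C2 through the C1 enolate instead of toward C5, the new alkene may form in part with the ring-trans geometry, and the base may start transannular aldol chemistry of the dione. The fallback sets out from the crude epoxide 5 and changes the activation from enolate to enamine. Pyrrolidine condenses only with the unhindered C6 carbonyl (C1 is α-branched) to give the C6 pyrrolidine enamine F2. Its nitrogen lone pair pushes through C5 and expels the C4 oxygen, giving the conjugated iminium acetate F3. Hydrolysis in aqueous acetic acid returns to the route at 6.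

On step 6: poor facial selectivity is the likely problem, because the only resident stereocentres are remote from C7 and the outcome rests on ring conformation. The fallback sets out from 8: if the alkylation delivers mainly the C7 epimer F4 (C11 on the α face), this is deprotonated again with LiN(i-Pr)2 to the lithium enolate F5 and protonated kinetically with 2,6-di-tert-butyl-4-methylphenol at −78 °C. The proton should enter from the exposed face that the electrophile used, which inverts C7 and returns to the route at 11.

On step 10: the peracid may prefer the β face of C8=C9, since both faces are flanked by parts of the lactone, and the opening would then give the C8 epimer; loss of the C3 silyloxy group through the C2 enolate is a second risk. The fallback sets out from 16: if the 8β,9β-epoxide F6 is what forms, DBU opens it to the 8β-hydroxy enone F7, which already has the C8 configuration of the target. It is acylated with retention by the mixed anhydride F8, made from 22 and 2-methyl-6-nitrobenzoic anhydride with 4-(dimethylamino)pyridine. This returns to the route at 23 without the Mitsunobu step.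

On step 14: elimination to the dienone or low conversion is likely, because the carbinol is hindered and allylic and the acid is α,α-disubstituted. The fallback sets out from 18: sulfonylation gives the 8α-mesylate F9, which is displaced with inversion by the cesium carboxylate F10 (from 22 and Cs2CO3) in toluene with 18-crown-6. This returns to the route at 23.

On step 15: oxygen may trap the C10 radical from the β face, or hydrogen-atom transfer may also reach C4=C5. The fallback sets out from 23 and replaces radical trapping by a reagent-controlled oxidation. Conjugate hydrosilylation with catalytic [(Ph3P)CuH]6 and Me2PhSiH gives the C1 dimethylphenylsilyl enol ether F11. The dioxirane generated from the Shi ketone and KHSO5 (ketone enantiomer chosen to reinforce α attack) epoxidises it in a Rubottom-type oxidation to the silyloxy epoxide F12. Mild aqueous acid opens this with loss of the silanol and returns to the route at 25.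

Further compounds
F1 | step 2 | fusion epoxide (4a,8a-epoxide of 2) | CC1=CCC23OC2(C1)CC=CC3C
F2 | step 3 | C6 pyrrolidine enamine of 5 | O=C1C[C@@H]2O[C@]2(C)C=C(N3CCCC3)C/C=C\C1C
F3 | step 3 | conjugated C6 pyrrolidinium (iminium) acetate of 6 | O=C1C[C@H](O)/C(C)=C\C(=[N+]2CCCC2)C/C=C\C1C.CC(=O)[O-]
F4 | step 6 | C7 epimer of 11 (C11 α) | C12(OCCO1)C[C@H](O[Si](C)(C)C(C)(C)C)/C(C)=C\C(=O)[C@@H](CC(=O)OC)/C=C\C2C
F5 | step 6 | lithium enolate of 11 (C6–OLi, C6=C7) | C12(OCCO1)C[C@H](O[Si](C)(C)C(C)(C)C)/C(C)=C\C(O[Li])=C(CC(=O)OC)/C=C\C2C
F6 | step 10 | 8β,9β-epoxide of 16 | O=C1C[C@H](O[Si](C)(C)C(C)(C)C)/C(C)=C\[C@H]2OC(=O)C[C@@H]2[C@@H]3O[C@@H]3C1C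
F7 | step 10 | 8β-hydroxy-9Z-en-1-one lactone (C8 epimer of 18) | O=C1C[C@H](O[Si](C)(C)C(C)(C)C)/C(C)=C\[C@H]2OC(=O)C[C@@H]2[C@H](O)/C=C1/C
F8 | step 10 | mixed anhydride of 22 and 2-methyl-6-nitrobenzoic acid | Cc1cccc([N+](=O)[O-])c1C(=O)OC(=O)[C@]1(C)O[C@@H]1C
F9 | step 14 | 8α-methanesulfonate of 18 | O=C1C[C@H](O[Si](C)(C)C(C)(C)C)/C(C)=C\[C@H]2OC(=O)C[C@@H]2[C@@H](OS(C)(=O)=O)/C=C1/C
F10 | step 14 | cesium (2R,3R)-2,3-dimethyloxirane-2-carboxylate | [Cs+].[O-]C(=O)[C@]1(C)O[C@@H]1C
F11 | step 15 | C1 dimethylphenylsilyl enol ether from 23 (C1=C10, C9 saturated) | C1(O[Si](C)(C)c4ccccc4)C[C@H](O[Si](C)(C)C(C)(C)C)/C(C)=C\[C@H]2OC(=O)C[C@@H]2[C@H](OC(=O)[C@]3(C)O[C@@H]3C)CC=1C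
F12 | step 15 | 1-(dimethylphenylsilyloxy)-1,10α-epoxide from F11 (C1 epimers) | C[Si](C)(c4ccccc4)OC15C[C@H](O[Si](C)(C)C(C)(C)C)/C(C)=C\[C@H]2OC(=O)C[C@@H]2[C@H](OC(=O)[C@]3(C)O[C@@H]3C)C[C@@]1(C)O5
A1 | alternative 1 | ten-membered cyclodec-4-yn-6-ol with C3 4-methoxybenzyl ether, C8 silyl ether, 1,10-epoxide and C7 tert-butyl acetate arm | O[C@@H]1C#C[C@@H](OCc2ccc(OC)cc2)C[C@H]3O[C@]3(C)C[C@@H](O[Si](C)(C)C(C)(C)C)[C@H]1CC(=O)OC(C)(C)C
A2 | alternative 1 | open-chain C5 iodoalkyne C6 aldehyde | IC#C[C@@H](OCc1ccc(OC)cc1)C[C@H]2O[C@]2(C)C[C@@H](O[Si](C)(C)C(C)(C)C)[C@@H](CC(=O)OC(C)(C)C)C=O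
A3 | alternative 2 | ten-membered 10-hydroxy-8-ketone lactone with C1 triethylsilyl and C3 tert-butyldimethylsilyl ethers | C1C(=O)O[C@@H]2/C=C(/C)[C@@H](O[Si](C)(C)C(C)(C)C)C[C@H](O[Si](CC)(CC)CC)[C@](C)(O)CC(=O)[C@@H]12
A4 | alternative 2 | open-chain C8 bromomethyl ketone with C10 methyl ketone on the preformed lactone | C1C(=O)O[C@H](/C=C(/C)[C@@H](O[Si](C)(C)C(C)(C)C)C[C@H](O[Si](CC)(CC)CC)C(C)=O)[C@H]1C(=O)CBr
A5 | alternative 3 | ten-membered (4Z,1(10)E)-dien-6-one with C3 silyl ether and C8 4-methoxybenzyl ether | O=C1/C=C(/C)[C@@H](O[Si](C)(C)C(C)(C)C)C/C=C(\C)/C[C@@H](OCc2ccc(OC)cc2)C1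
A6 | alternative 3 | potassium alkoxide of the trans 1-(2-alkoxyvinyl)-6-isopropenyl cyclohex-2-enol | [K+].[O-][C@]1(/C=C/OCc2ccc(OC)cc2)C=C(C)[C@@H](O[Si](C)(C)C(C)(C)C)C[C@@H]1C(C)=C
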